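## Retrosynthetic overview

1. Target ⇐ its O‑TBS ether by desilylation; the stereocentre comes from L‑glutamic acid 5‑benzyl ester (diazotisation with retention).
2. The only ring is formed second to last, by intramolecular Claisen (Dieckmann‑type) closure of an acyclic 2‑silyloxy‑5,7‑dioxo ester (ring C1–C2 bond).
3. Key fragment union: crossed Claisen condensation of the kinetic lithium enolate of (13Z,15E)‑heptadeca‑13,15‑dien‑2‑one with the N‑acylbenzotriazole of O‑TBS (S)‑2‑hydroxyglutaric acid 1‑methyl ester (future ring C2–C3 bond).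
4. Dienone ⇐ Z‑selective Wittig reaction of a ketal‑protected C13 phosphonium ylide with (E)‑crotonaldehyde; the bromo ketone comes from tert‑butyl acetoacetate and 1,10‑dibromodecane.

Assumption: the target is one enol tautomer of a β‑triketone; 20 and 21 are drawn in the tautomer of the given SMILES and the tautomers interconvert freely.

## Route

Step 1
Reactants: 1 L‑glutamic acid 5‑benzyl ester, (2S)‑2‑amino‑5‑(benzyloxy)‑5‑oxopentanoic acid
Product: 2 (2S)‑5‑(benzyloxy)‑2‑hydroxy‑5‑oxopentanoic acid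
Conditions: NaNO2 (2 equiv), 1 M H2SO4 (aq)/1,4‑dioxane, 0 °C → rt, 16 h
Reagents that add atoms: water (O)
Why: Diazotisation (van Slyke‑type deamination) in which the α‑carboxylate displaces N2 to an α‑lactone that water opens, so two inversions give the (S)‑hydroxy acid with net retention while the benzyl ester is untouched.

Step 2
Reactants: 2 (2S)‑5‑(benzyloxy)‑2‑hydroxy‑5‑oxopentanoic acid
Product: 3 5‑benzyl 1‑methyl (2S)‑2‑hydroxypentanedioate
Conditions: MeI (1.5 equiv), KHCO3 (1.5 equiv), DMF, rt, 12 h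
Reagents that add atoms: iodomethane (CI)
Why: SN2 O‑alkylation of the carboxylate, with a base too weak to deprotonate the alcohol or the α‑C–H, so there is no ether formation and no racemisation.

Step 3
Reactants: 3 5‑benzyl 1‑methyl (2S)‑2‑hydroxypentanedioate
Product: 4 5‑benzyl 1‑methyl (2S)‑2‑[(tert‑butyldimethylsilyl)oxy]pentanedioate
Conditions: TBSCl (1.3 equiv), imidazole (2.5 equiv), DMF, rt, 12 h
Reagents that add atoms: tert‑butyldimethylsilyl chloride (CC(C)(C)[Si](C)(C)Cl)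
Why: Corey silylation of the secondary alcohol, which also blocks lactonisation onto the benzyl ester; the stereocentre is not involved.

Step 4
Reactants: 4 5‑benzyl 1‑methyl (2S)‑2‑[(tert‑butyldimethylsilyl)oxy]pentanedioate
Product: 5 (4S)‑4‑[(tert‑butyldimethylsilyl)oxy]‑5‑methoxy‑5‑oxopentanoic acid
Conditions: H2 (1 atm), 10% Pd/C, EtOAc, rt, 3 h
Reagents that add atoms: none
Why: Hydrogenolysis of the benzyl ester frees only the C5 carboxyl; the methyl ester and the TBS ether are inert in EtOAc.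

Step 5
Reactants: 5 (4S)‑4‑[(tert‑butyldimethylsilyl)oxy]‑5‑methoxy‑5‑oxopentanoic acid
Product: 6 methyl (2S)‑5‑(1H‑benzotriazol‑1‑yl)‑2‑[(tert‑butyldimethylsilyl)oxy]‑5‑oxopentanoate
Conditions: 1H‑benzotriazole (1.1 equiv), DCC (1.1 equiv), CH2Cl2, 0 °C → rt, 4 h
Reagents that add atoms: 1H‑benzotriazole (c1ccc2[nH]nnc2c1)
Why: Carbodiimide coupling gives a stable, isolable N‑acylbenzotriazole under neutral conditions that leave the TBS ether and the remote stereocentre alone.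

Step 6
Reactants: 7 tert‑butyl 3‑oxobutanoate (tert‑butyl acetoacetate); 8 1,10‑dibromodecane
Product: 9 tert‑butyl 2‑acetyl‑12‑bromododecanoate (racemic)
Conditions: NaH (1.0 equiv), THF/DMF 4:1, 0 °C; then 8 (3 equiv), 60 °C, 12 h
Reagents that add atoms: none
Why: Acetoacetic ester C‑alkylation, with excess dibromide (recovered) to suppress double displacement.

Step 7
Reactants: 9 tert‑butyl 2‑acetyl‑12‑bromododecanoate (racemic)
Product: 11 13‑bromotridecan‑2‑one, via β‑keto acid 10 (not isolated)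
Conditions: TsOH·H2O (0.1 equiv), toluene, 100 °C, 3 h
Reagents that add atoms: none
Why: Acid‑catalysed loss of isobutene from the tert‑butyl ester followed by thermal decarboxylation of the β‑keto acid gives the methyl ketone without touching the primary bromide.

Step 8
Reactants: 11 13‑bromotridecan‑2‑one
Product: 12 2‑(11‑bromoundecyl)‑2‑methyl‑1,3‑dioxolane
Conditions: ethylene glycol (3 equiv), TsOH·H2O (cat.), toluene, reflux, Dean–Stark, 6 h
Reagents that add atoms: ethane‑1,2‑diol (OCCO)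
Why: Ketalisation with azeotropic water removal masks the ketone against the ylide chemistry that follows.

Step 9
Reactants: 12 2‑(11‑bromoundecyl)‑2‑methyl‑1,3‑dioxolane
Product: 13 [11‑(2‑methyl‑1,3‑dioxolan‑2‑yl)undecyl]triphenylphosphonium bromide
Conditions: PPh3 (1.2 equiv), K2CO3 (0.05 equiv), MeCN, reflux, 48 h
Reagents that add atoms: triphenylphosphine (c1ccc(cc1)P(c1ccccc1)c1ccccc1)
Why: SN2 quaternisation of the primary bromide, with a trace of base to keep the ketal safe from adventitious HBr.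

Step 10
Reactants: 13 [11‑(2‑methyl‑1,3‑dioxolan‑2‑yl)undecyl]triphenylphosphonium bromide; 14 (E)‑but‑2‑enal (crotonaldehyde)
Product: 16 2‑methyl‑2‑[(11Z,13E)‑pentadeca‑11,13‑dien‑1‑yl]‑1,3‑dioxolane, via phosphonium ylide 15 (not isolated)
Conditions: NaN(SiMe3)2 (1.0 equiv), THF, −78 → 0 °C; then 14 (1.2 equiv), −78 °C → rt; tetracyanoethylene (0.1 equiv) before chromatography
Reagents that add atoms: none
Why: Wittig reaction of a lithium‑free non‑stabilised ylide, whose kinetic cis‑oxaphosphetane sets the new double bond Z (about 92:8) while the E bond of crotonaldehyde is carried through; the minor E,E isomer is removed as its Diels–Alder adduct with tetracyanoethylene.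

Step 11
Reactants: 16 2‑methyl‑2‑[(11Z,13E)‑pentadeca‑11,13‑dien‑1‑yl]‑1,3‑dioxolane
Product: 17 (13Z,15E)‑heptadeca‑13,15‑dien‑2‑one
Conditions: 1 M HCl (aq)/THF 1:4, rt, 3 h, dark
Reagents that add atoms: water (O)
Why: Acid‑catalysed ketal hydrolysis under conditions too mild to protonate or isomerise the conjugated diene.

Step 12
Reactants: 17 (13Z,15E)‑heptadeca‑13,15‑dien‑2‑one; 6 methyl (2S)‑5‑(1H‑benzotriazol‑1‑yl)‑2‑[(tert‑butyldimethylsilyl)oxy]‑5‑oxopentanoate
Product: 19 methyl (2S,18Z,20E)‑2‑[(tert‑butyldimethylsilyl)oxy]‑5,7‑dioxodocosa‑18,20‑dienoate, via lithium enolate 18 (not isolated)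
Conditions: LiN(SiMe3)2 (2.0 equiv), 17 (2.0 equiv), THF, −78 °C, 45 min; then 6 (1.0 equiv), −78 → −30 °C; AcOH (2.2 equiv), −78 °C
Reagents that add atoms: none
Why: Crossed Claisen condensation in which the kinetic methyl‑side enolate is C‑acylated by the acylbenzotriazole (far more electrophilic than the methyl ester), the second equivalent of enolate deprotonating the β‑diketone as it forms (excess 17 is recovered); the stereocentre is remote and untouched.

Step 13
Reactants: 19 methyl (2S,18Z,20E)‑2‑[(tert‑butyldimethylsilyl)oxy]‑5,7‑dioxodocosa‑18,20‑dienoate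
Product: 20 (6S)‑6‑[(tert‑butyldimethylsilyl)oxy]‑2‑[(12Z,14E)‑hexadeca‑12,14‑dienoyl]‑3‑hydroxycyclohex‑2‑en‑1‑one
Conditions: KOtBu (2.0 equiv), THF, 0 °C → rt, 2 h (40 °C if slow); cold 1 M HCl to pH 3
Reagents that add atoms: none
Why: Intramolecular Claisen (Dieckmann‑type) C‑acylation of the β‑diketone enolate by the methyl ester, where only the six‑membered closure is geometrically possible and the very acidic β‑triketone anion is the thermodynamic sink; the α‑silyloxy C–H of the already anionic substrate is not deprotonated, so (S) is kept.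

Step 14
Reactants: 20 (6S)‑6‑[(tert‑butyldimethylsilyl)oxy]‑2‑[(12Z,14E)‑hexadeca‑12,14‑dienoyl]‑3‑hydroxycyclohex‑2‑en‑1‑one
Product: 21 (6S)‑2‑[(12Z,14E)‑hexadeca‑12,14‑dienoyl]‑3,6‑dihydroxycyclohex‑2‑en‑1‑one (CNP0144157.1)
Conditions: HF·pyridine, THF/pyridine, 0 °C → rt, 4 h, polypropylene vessel, dark
Reagents that add atoms: none
Why: Fluoride‑driven Si–O cleavage (desilylation) breaks no bond at the stereocentre and leaves the acid‑stable triketone and the diene intact.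

## Compound list

1 | L‑glutamic acid 5‑benzyl ester, (2S)‑2‑amino‑5‑(benzyloxy)‑5‑oxopentanoic acid | N[C@@H](CCC(=O)OCc1ccccc1)C(=O)O | starting material
2 | (2S)‑5‑(benzyloxy)‑2‑hydroxy‑5‑oxopentanoic acid | O[C@@H](CCC(=O)OCc1ccccc1)C(=O)O | intermediate
3 | 5‑benzyl 1‑methyl (2S)‑2‑hydroxypentanedioate | O[C@@H](CCC(=O)OCc1ccccc1)C(=O)OC | intermediate
4 | 5‑benzyl 1‑methyl (2S)‑2‑[(tert‑butyldimethylsilyl)oxy]pentanedioate | CC(C)(C)[Si](C)(C)O[C@@H](CCC(=O)OCc1ccccc1)C(=O)OC | intermediate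
5 | (4S)‑4‑[(tert‑butyldimethylsilyl)oxy]‑5‑methoxy‑5‑oxopentanoic acid | CC(C)(C)[Si](C)(C)O[C@@H](CCC(=O)O)C(=O)OC | intermediate
6 | methyl (2S)‑5‑(1H‑benzotriazol‑1‑yl)‑2‑[(tert‑butyldimethylsilyl)oxy]‑5‑oxopentanoate | CC(C)(C)[Si](C)(C)O[C@@H](CCC(=O)n1nnc2ccccc12)C(=O)OC | intermediate
7 | tert‑butyl 3‑oxobutanoate (tert‑butyl acetoacetate) | CC(=O)CC(=O)OC(C)(C)C | starting material
8 | 1,10‑dibromodecane | BrCCCCCCCCCCBr | starting material
9 | tert‑butyl 2‑acetyl‑12‑bromododecanoate (racemic) | CC(=O)C(CCCCCCCCCCBr)C(=O)OC(C)(C)C | intermediate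
10 | 2‑acetyl‑12‑bromododecanoic acid (racemic β‑keto acid, not isolated) | CC(=O)C(CCCCCCCCCCBr)C(=O)O | intermediate
11 | 13‑bromotridecan‑2‑one | CC(=O)CCCCCCCCCCCBr | intermediate
12 | 2‑(11‑bromoundecyl)‑2‑methyl‑1,3‑dioxolane | CC1(CCCCCCCCCCCBr)OCCO1 | intermediate
13 | [11‑(2‑methyl‑1,3‑dioxolan‑2‑yl)undecyl]triphenylphosphonium bromide | CC1(CCCCCCCCCCC[P+](c2ccccc2)(c2ccccc2)c2ccccc2)OCCO1.[Br-] | intermediate
14 | (E)‑but‑2‑enal (crotonaldehyde) | C/C=C/C=O | starting material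
15 | [11‑(2‑methyl‑1,3‑dioxolan‑2‑yl)undecylidene]triphenylphosphorane (ylide, not isolated) | CC1(CCCCCCCCCCC=P(c2ccccc2)(c2ccccc2)c2ccccc2)OCCO1 | intermediate
16 | 2‑methyl‑2‑[(11Z,13E)‑pentadeca‑11,13‑dien‑1‑yl]‑1,3‑dioxolane | CC1(CCCCCCCCCC/C=C\C=C\C)OCCO1 | intermediate
17 | (13Z,15E)‑heptadeca‑13,15‑dien‑2‑one | CC(=O)CCCCCCCCCC/C=C\C=C\C | intermediate
18 | lithium (13Z,15E)‑heptadeca‑1,13,15‑trien‑2‑olate (not isolated) | [Li+].[O-]C(=C)CCCCCCCCCC/C=C\C=C\C | intermediate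
19 | methyl (2S,18Z,20E)‑2‑[(tert‑butyldimethylsilyl)oxy]‑5,7‑dioxodocosa‑18,20‑dienoate | CC(C)(C)[Si](C)(C)O[C@@H](CCC(=O)CC(=O)CCCCCCCCCC/C=C\C=C\C)C(=O)OC | intermediate
20 | (6S)‑6‑[(tert‑butyldimethylsilyl)oxy]‑2‑[(12Z,14E)‑hexadeca‑12,14‑dienoyl]‑3‑hydroxycyclohex‑2‑en‑1‑one | C/C=C/C=C\CCCCCCCCCCC(=O)C1=C(O)CC[C@H](O[Si](C)(C)C(C)(C)C)C1=O | intermediate
21 | (6S)‑2‑[(12Z,14E)‑hexadeca‑12,14‑dienoyl]‑3,6‑dihydroxycyclohex‑2‑en‑1‑one (CNP0144157.1) | C/C=C/C=C\CCCCCCCCCCC(=O)C1=C(O)CC[C@H](O)C1=O | target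

## Step count and risks

Total step count: 14. Longest linear sequence: 9 steps (7 and 8 → 21, steps 6–14); the glutamate branch is 8 steps (1 → 21).

Steps most likely to fail:

Step 12 (crossed Claisen: O‑acylation, double acylation or wrong‑side enolate). The fallback sets out from 5 and comes back at 19, replacing the acylation by an aldol addition and an oxidation. Acid 5 is coupled with EtSH (DCC, catalytic DMAP, CH2Cl2, 0 °C) to the thioester methyl (2S)‑2‑[(tert‑butyldimethylsilyl)oxy]‑5‑(ethylsulfanyl)‑5‑oxopentanoate F1. Fukuyama reduction (Et3SiH, 10% Pd/C, acetone, rt) then gives the aldehyde methyl (2S)‑2‑[(tert‑butyldimethylsilyl)oxy]‑5‑oxopentanoate F2. Aldol addition of lithium enolate 18 (1.1 equiv, THF, −78 °C, AcOH quench at −78 °C to prevent lactonisation) gives the β‑hydroxy ketone methyl (2S,18Z,20E)‑2‑[(tert‑butyldimethylsilyl)oxy]‑5‑hydroxy‑7‑oxodocosa‑18,20‑dienoate F3 as a mixture of C5 epimers. Dess–Martin periodinane (NaHCO3, CH2Cl2, 0 °C) oxidises both epimers to 19.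

Step 13 (ring closure: slow attack on the hindered α‑silyloxy ester, or partial epimerisation under alkoxide). The fallback sets out from 19 and comes back at 20, activating the carboxyl instead of relying on alkoxide. The methyl ester is saponified (LiOH, THF/H2O, 0 °C) to the acid (2S,18Z,20E)‑2‑[(tert‑butyldimethylsilyl)oxy]‑5,7‑dioxodocosa‑18,20‑dienoic acid F4. 1,1'‑Carbonyldiimidazole (THF, rt) converts it into the acyl imidazole (2S,18Z,20E)‑2‑[(tert‑butyldimethylsilyl)oxy]‑1‑(1H‑imidazol‑1‑yl)docosa‑18,20‑diene‑1,5,7‑trione F5. Soft enolisation with MgBr2·OEt2 and i‑Pr2NEt (CH2Cl2, 0 °C → rt) then closes the ring by C‑acylation of the magnesium diketonate, giving 20.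

Step 10 (Z/E selectivity of the Wittig reaction and separation of the E,E isomer). The fallback sets out from 12 and comes back at 16, fixing both geometries by stereospecific cross‑coupling. Kornblum oxidation of 12 (DMSO, NaHCO3, 120 °C) gives the aldehyde 11‑(2‑methyl‑1,3‑dioxolan‑2‑yl)undecanal F6. Iodo‑olefination with Ph3P=CHI (from [Ph3PCH2I]I and NaN(SiMe3)2, THF/DMPU, −78 °C) gives the vinyl iodide 2‑[(11Z)‑12‑iodododec‑11‑en‑1‑yl]‑2‑methyl‑1,3‑dioxolane F7 (Z ≥ 95:5). Suzuki coupling with (E)‑prop‑1‑en‑1‑ylboronic acid (Pd(PPh3)4, aqueous K3PO4, THF, 50 °C) joins the two alkenes with retention of both geometries to give 16.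

## Further compounds

F1 | step 12 | methyl (2S)‑2‑[(tert‑butyldimethylsilyl)oxy]‑5‑(ethylsulfanyl)‑5‑oxopentanoate | CC(C)(C)[Si](C)(C)O[C@@H](CCC(=O)SCC)C(=O)OC
F2 | step 12 | methyl (2S)‑2‑[(tert‑butyldimethylsilyl)oxy]‑5‑oxopentanoate | CC(C)(C)[Si](C)(C)O[C@@H](CCC=O)C(=O)OC
F3 | step 12 | methyl (2S,18Z,20E)‑2‑[(tert‑butyldimethylsilyl)oxy]‑5‑hydroxy‑7‑oxodocosa‑18,20‑dienoate (C5 epimers) | CC(C)(C)[Si](C)(C)O[C@@H](CCC(O)CC(=O)CCCCCCCCCC/C=C\C=C\C)C(=O)OC
F4 | step 13 | (2S,18Z,20E)‑2‑[(tert‑butyldimethylsilyl)oxy]‑5,7‑dioxodocosa‑18,20‑dienoic acid | CC(C)(C)[Si](C)(C)O[C@@H](CCC(=O)CC(=O)CCCCCCCCCC/C=C\C=C\C)C(=O)O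
F5 | step 13 | (2S,18Z,20E)‑2‑[(tert‑butyldimethylsilyl)oxy]‑1‑(1H‑imidazol‑1‑yl)docosa‑18,20‑diene‑1,5,7‑trione | CC(C)(C)[Si](C)(C)O[C@@H](CCC(=O)CC(=O)CCCCCCCCCC/C=C\C=C\C)C(=O)n1ccnc1
F6 | step 10 | 11‑(2‑methyl‑1,3‑dioxolan‑2‑yl)undecanal | CC1(CCCCCCCCCCC=O)OCCO1
F7 | step 10 | 2‑[(11Z)‑12‑iodododec‑11‑en‑1‑yl]‑2‑methyl‑1,3‑dioxolane | CC1(CCCCCCCCCC/C=C\I)OCCO1
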